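The dusk run grew slow long before it lacked starting material: at 20.0 min it still held 26.4% of its charge. As my measure of working catalyst I took the target gained per minute per starting material present.

| setting | dusk | winter | flask |
|---|---|---|---|
| starting material | 0.025 M | 0.038 M | 0.050 M |
| second substrate | 0.035 M | 0.035 M | 0.0350 M |
| free enzyme | 5 µM | 5 µM | 5.0 µM |
| impurity | 5.1 µM | 5.1 µM | 5.1 µM |
| remark | run made earlier | run made earlier |  |

| run | time / min | target / % | starting material / % |
|---|---|---|---|
| dusk | 2.00 | 14.9 | 74.7 |
| dusk | 5.00 | 22.7 | 55.1 |
| dusk | 10.0 | 29.0 | 39.4 |
| dusk | 15.0 | 30.9 | 30.7 |
| dusk | 20.0 | 32.6 | 26.4 |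
| winter | 2.00 | 11.7 | 78.0 |
| winter | 5.00 | 18.8 | 58.0 |
| winter | 10.0 | 24.8 | 40.9 |
| winter | 15.0 | 26.6 | 33.1 |
| winter | 20.0 | 28.7 | 28.0 |

(standard deviation of a reading: 0.3 percentage points)

- factor on the rate of making target when 30% of the starting material are converted if free enzyme is charged twice over
- factor on the rate when 30% of the starting material are converted if free enzyme is charged at 50 µM instead

- what has gone from starting material into another species counts as reacted, even if it can come back
- no earlier run changes the charge of free enzyme; that part of a forecast is a guess

I asked in two ways how much catalyst still worked. The readings came first. From the first interval to the last, my measure fell to 0.140 of its first value in the dusk run and to 0.209 in the winter run. The charges came second. I defined the cover as the impurity charge over the free enzyme charge, and in these flasks it is 1.02. Above one, the impurity charge could take the whole enzyme charge.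

Both ways pointed to a dying catalyst, but they parted on the moment. The cover tells the end. The second interval, which holds 30% conversion in both runs, still showed 0.470 and 0.529 of the first value. I took the mean, 0.500, as the flask's working share, and this was a guess, since no run changed the enzyme.

Doubling the charge makes the cover 0.510, and 50 µM makes it 0.102. Plain proportion keeps the working share fixed, and that is where it cheats. Counting the surplus beyond the cover against the working share gave me estimated factors of 1.96 and 18.0.

The forecast, 3 and 22, held that “the catalyst is dying rather than being product-inhibited”, and stood above my figures . The simulation gave 2.99 and 20.1, also above mine .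

    free enzyme + impurity → spent catalyst (k = 47000 L mol⁻¹ s⁻¹)
    first complex → loaded enzyme + first product (k = 120 s⁻¹)
    starting material ⇌ dormant form (K = 2.00, k = 0.00110 s⁻¹)
    starting material + free enzyme ⇌ first complex (K = 200 L mol⁻¹, k = 12000 L mol⁻¹ s⁻¹)
    second substrate + loaded enzyme ⇌ second complex (K = 39.0 L mol⁻¹, k = 18000 L mol⁻¹ s⁻¹)
    second complex → free enzyme + target (k = 22.0 s⁻¹)

In the flask, free enzyme met impurity while the round turned: spent catalyst stood at 52.6% after 2.50 min and 96.2% after 25.0 min, which is the cover times the 94.3% of impurity used, 96.2%. At 50 µM the cover leaves 89.8% of the charge beyond the impurity's reach, and the factor was 20.1. Meanwhile, in the flask, starting material passed into dormant form, which stood at 13.7% after 2.50 min and 46.0% after 25.0 min.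

The runs are simulated with constants of no real substance.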